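The disconnection cuts the bond between the ring-fusion CH beside the gem-dimethyl carbon (C5) and the γ-lactone carbinol CH (C6). This bond is common to carbocycle B and the γ-lactone, so C5 is the one-atom bridge of a 6-oxabicyclo[3.2.1]octan-7-one. The precursor is a 1,1-disubstituted cyclohexa-2,5-diene spiro-linked to a seven-membered phenylthio lactone; an α-acyloxy radical at C6 adds 5-exo to one of the two equivalent diene arms. One operation closes ring B and the γ-lactone, breaks the hidden symmetry of ring A and sets C5, C6 and C10 under control of the preformed cyclopentene–δ-lactone bicycle.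

Key step: step 10

Numbering used below (terpenoid style): ring A = C1, C2, C3 (acetoxy), C4 (gem-dimethyl), C5, C10; ring B = C5 to C10; C19 = γ-lactone carbonyl on C10; ring C = C8, C9, C11, C12, C13; the δ-lactone (ring D) runs C9–O–C(=O)–C(=CH2)–C13.

Remark on the chemistry: centres that are destroyed later (sulfoxide sulfur, C8 in 10, C6 in 19, the aminomethyl-bearing carbon in 29 and 30) are carried as epimer mixtures and are left undefined in the SMILES.

Step 1
Reactants: 1 2-methylcyclopentane-1,3-dione
Product: 2 2-methyl-3-oxocyclopent-1-en-1-yl trifluoromethanesulfonate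
Conditions: (CF3SO2)2O, pyridine, CH2Cl2, −78 to 0 °C
Reagents that add atoms: trifluoromethanesulfonic anhydride, O=S(=O)(OS(=O)(=O)C(F)(F)F)C(F)(F)F
Why: O-sulfonylation of the enol of a cyclic 1,3-diketone (enol triflate formation) should give the vinylogous acyl triflate; no stereocentre is formed.

Step 2
Reactants: 2 2-methyl-3-oxocyclopent-1-en-1-yl trifluoromethanesulfonate
Product: 3 methyl 2-methyl-3-oxocyclopent-1-ene-1-carboxylate
Conditions: Pd(OAc)2 (cat.), Ph2P(CH2)3PPh2, CO (1 atm), MeOH, Et3N, DMF, 60 °C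
Reagents that add atoms: carbon monoxide, [C-]#[O+]; methanol, CO
Why: Palladium-catalysed alkoxycarbonylation of a vinyl triflate (oxidative addition, CO insertion, methanolysis) should place the ester on the future C13.

Step 3
Reactants: 3 methyl 2-methyl-3-oxocyclopent-1-ene-1-carboxylate
Product: 4 methyl (R)-3-hydroxy-2-methylcyclopent-1-ene-1-carboxylate
Conditions: (S)-1-methyl-3,3-diphenyltetrahydro-1H,3H-pyrrolo[1,2-c][1,3,2]oxazaborole (cat.), BH3·SMe2, THF, −20 °C; then MeOH
Reagents that add atoms: none
Why: Corey–Bakshi–Shibata reduction, in which the oxazaborolidine–borane complex tells the large substituted-alkene arm from the small CH2 arm of the ketone, so the (S)-catalyst should deliver the (R)-carbinol that later relays its configuration to C13.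

Step 4
Reactants: 4 methyl (R)-3-hydroxy-2-methylcyclopent-1-ene-1-carboxylate
Product: 7 methyl (S)-1-(2-methoxy-2-oxoethyl)-2-methylcyclopent-2-ene-1-carboxylate, via mixed orthoester 5 (not isolated), via ketene acetal 6 (not isolated)
Conditions: CH3C(OMe)3, EtCO2H (cat.), xylene, 140 °C, MeOH distilled off
Reagents that add atoms: trimethyl orthoacetate, CC(OC)(OC)OC
Why: Johnson–Claisen rearrangement, whose suprafacial [3,3] shift of the ketene acetal delivers CH2CO2Me to C13 on the face of the former C–O bond, so the quaternary centre is set by chirality transfer and the alkene moves to C11=C12.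

Step 5
Reactants: 7 methyl (S)-1-(2-methoxy-2-oxoethyl)-2-methylcyclopent-2-ene-1-carboxylate
Product: 8 methyl (S)-1-(2-methoxy-2-oxoethyl)-2-methyl-4-oxocyclopent-2-ene-1-carboxylate
Conditions: Rh2(C6H10NO)4 (dirhodium tetrakis(caprolactamate), cat.), t-BuOOH, K2CO3, CH2Cl2, rt
Reagents that add atoms: tert-butyl hydroperoxide, CC(C)(C)OO
Why: Catalytic allylic oxidation with t-BuOOH should convert the only ring CH2 allylic to C11=C12 into the C9 ketone; the quaternary centre is not touched.

Step 6
Reactants: 8 methyl (S)-1-(2-methoxy-2-oxoethyl)-2-methyl-4-oxocyclopent-2-ene-1-carboxylate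
Product: 10 methyl 1-(2-methoxy-2-oxoethyl)-2-methyl-4-oxo-5-[2-(phenylsulfinyl)ethyl]cyclopent-2-ene-1-carboxylate (C8 epimers; sulfur epimers), via lithium dienolate 9 (not isolated)
Conditions: LiN(i-Pr)2, THF, −78 °C; phenyl vinyl sulfoxide, −78 to −20 °C; aq. NH4Cl
Reagents that add atoms: phenyl vinyl sulfoxide, C=CS(=O)c1ccccc1
Why: Kinetic α'-deprotonation of the cyclopentenone followed by Michael addition of the enolate to the vinyl sulfoxide should attach the C7–C6 unit; the new C8 centre is epimeric and is planarised again in step 7.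

Step 7
Reactants: 10 methyl 1-(2-methoxy-2-oxoethyl)-2-methyl-4-oxo-5-[2-(phenylsulfinyl)ethyl]cyclopent-2-ene-1-carboxylate
Product: 12 methyl 1-(2-methoxy-2-oxoethyl)-2,5-dimethyl-4-oxo-5-[2-(phenylsulfinyl)ethyl]cyclopent-2-ene-1-carboxylate (5-methyl cis to the ring CO2Me; sulfur epimers), via lithium enolate 11 (not isolated)
Conditions: LiN(i-Pr)2, THF, −78 °C; MeI, DMPU, −78 to −20 °C
Reagents that add atoms: iodomethane, CI
Why: Enolate alkylation, in which iodomethane should approach the tetrasubstituted enolate anti to the bulkier CH2CO2Me group on the neighbouring quaternary C13, placing methyl cis to CO2Me and the sulfinylethyl chain cis to CH2CO2Me at C8.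

Step 8
Reactants: 12 methyl 1-(2-methoxy-2-oxoethyl)-2,5-dimethyl-4-oxo-5-[2-(phenylsulfinyl)ethyl]cyclopent-2-ene-1-carboxylate; 13 benzoic acid
Product: 16 1-[5-(methoxycarbonyl)-6,8-dimethyl-3-oxo-8-[2-(phenylsulfinyl)ethyl]-2-oxabicyclo[3.2.1]oct-6-en-1-yl]cyclohexa-2,5-diene-1-carboxylic acid, via dilithium dienediolate 14 (not isolated), via dilithium aldolate 15 (not isolated)
Conditions: 13, Li, NH3(l), THF, −78 °C; isoprene; NH3 removed; 12, THF, −78 to 0 °C; 1 M HCl to pH 3, 0 °C
Reagents that add atoms: none
Why: Birch reduction of benzoic acid gives the carboxylate dienolate, whose reversible aldol addition to the C9 ketone is drained by lactonisation of the tertiary alkoxide onto the cis CH2CO2Me arm, so only the adduct with C9–O cis to that arm (attack anti to the C8 side chain) should accumulate; C10 is not yet a stereocentre because the diene ring is symmetric.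

Step 9
Reactants: 16 1-[5-(methoxycarbonyl)-6,8-dimethyl-3-oxo-8-[2-(phenylsulfinyl)ethyl]-2-oxabicyclo[3.2.1]oct-6-en-1-yl]cyclohexa-2,5-diene-1-carboxylic acid
Product: 19 seven-membered phenylthio lactone (C19 carboxyl esterified onto the sulfur-bearing C6; spiro at C10; C6 epimers), via acyloxysulfonium carboxylate 17 (not isolated), via thionium carboxylate 18 (not isolated)
Conditions: (CF3CO)2O, 2,6-lutidine, CH2Cl2 (0.005 M), −78 to 0 °C
Reagents that add atoms: none
Why: Intramolecular Pummerer reaction, in which O-acylation of the sulfoxide and loss of trifluoroacetate give the thionium ion at C6 and the C19 carboxylate captures it (7-exo) to form the O,S-acetal lactone; the C6 centre forms as a mixture that is erased in step 10.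

Step 10
Reactants: 19 seven-membered phenylthio lactone
Product: 22 pentacyclic bis-lactone with C1=C2 in ring A (C5–H anti to the γ-lactone bridge; ring D still without its methylene), via C6 radical 20 (not isolated), via C4 radical 21 (not isolated)
Conditions: Bu3SnH (slow addition), azobisisobutyronitrile (cat.), benzene (0.01 M), 80 °C
Reagents that add atoms: none
Why: Bu3Sn• removes PhS from the O,S-acetal carbon C6 to give the α-acyloxyalkyl radical 20, which adds 5-exo-trig to C5 of one diene arm to give the secondary C4 radical 21, reduced by Bu3SnH. The closest known reaction type is the tin hydride cyclisation of α-oxygenated radicals from O,S-acetals, applied as a desymmetrising radical cyclisation of a 1-substituted cyclohexa-2,5-diene-1-carboxylate. The γ-lactone closes in the 5-exo mode and, because C6 is already tied to C10 through C7–C8–C9, the same bond closes ring B transannularly across the seven-membered lactone as the six-membered ring of a 6-oxabicyclo[3.2.1]octanone. The lactone tether forces C6 onto the ring-A face that carries C19, which fixes C5 (H anti to C19) and the bridgehead C6, while C10 becomes a stereocentre through the choice between the two arms. Only one arm lets ring B form as a chair whose C8–C9 torsion matches the one imposed by the rigid cyclopentene–δ-lactone bicycle, the other arm requiring a boat. The step needs cyclisation to outrun direct reduction and it needs arm selectivity, to be secured by dilute stannane and by this chair preference.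

Step 11
Reactants: 22 pentacyclic bis-lactone with C1=C2 in ring A
Product: 23 ring-A enone (C1=C2–C3=O)
Conditions: Rh2(C6H10NO)4 (cat.), t-BuOOH, K2CO3, CH2Cl2, rt
Reagents that add atoms: tert-butyl hydroperoxide, CC(C)(C)OO
Why: Allylic oxidation of C3, the only secondary allylic CH2 in the molecule, should give the enone without touching a stereocentre.

Step 12
Reactants: 23 ring-A enone
Product: 25 4,4-dimethyl enone, via monomethyl enone 24 (not isolated)
Conditions: KN(SiMe3)2, THF, −78 °C; MeI; then KN(SiMe3)2; MeI (same flask)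
Reagents that add atoms: iodomethane, CI
Why: Twofold α'-alkylation of the enone through its cross-conjugated potassium enolate, which can form only at C4 because C2 is vinylic and C10 quaternary, should install the gem-dimethyl group; the lactone α-CH2 is much less acidic.

Step 13
Reactants: 25 4,4-dimethyl enone
Product: 26 4,4-dimethyl-3-ketone (ring A saturated)
Conditions: RhCl(PPh3)3 (cat.), H2 (1 atm), benzene/EtOH, rt
Reagents that add atoms: none
Why: Homogeneous hydrogenation should saturate the disubstituted enone C1=C2 bond, the trisubstituted C11=C12 alkene between two quaternary carbons being far slower and the allylic lactone not being cleaved.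

Step 14
Reactants: 26 4,4-dimethyl-3-ketone
Product: 27 axial (3S) alcohol, OH cis to C5–H
Conditions: KBH(s-Bu)3, THF, −78 °C; aq. NH4Cl
Reagents that add atoms: none
Why: Reduction with a bulky trialkylborohydride, which attacks the 4,4-dimethyl-3-ketone from the equatorial side, should give the axial alcohol cis to C5–H; esters and lactones survive at −78 °C.

Step 15
Reactants: 27 axial (3S) alcohol
Product: 31 α-methylene δ-lactone alcohol (deacetyl target), via dilithium alkoxide enolate 28 (not isolated), via Mannich base 29 (not isolated), via ammonium iodide 30 (not isolated)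
Conditions: LiN(i-Pr)2 (2.5 equiv), THF, −78 °C; CH2=NMe2+ I−; aq. NH4Cl; then MeI, CH2Cl2/MeOH, rt; then aq. NaHCO3
Reagents that add atoms: N,N-dimethylmethyleneiminium iodide, C=[N+](C)C.[I-]
Why: Mannich α-methylenation, in which the only enolisable carbonyl left (the δ-lactone) is aminomethylated and N-methylation followed by base-induced elimination of trimethylamine should give the exocyclic methylene.

Step 16
Reactants: 31 α-methylene δ-lactone alcohol
Product: 32 target
Conditions: Ac2O, Et3N, 4-(dimethylamino)pyridine (cat.), CH2Cl2, rt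
Reagents that add atoms: acetic anhydride, CC(=O)OC(C)=O
Why: Nucleophile-catalysed acylation of the hindered axial secondary alcohol should give the acetate with retention at C3.

Compound list
1 | 2-methylcyclopentane-1,3-dione | CC1C(=O)CCC1=O | starting material
2 | 2-methyl-3-oxocyclopent-1-en-1-yl trifluoromethanesulfonate | CC1=C(OS(=O)(=O)C(F)(F)F)CCC1=O | intermediate
3 | methyl 2-methyl-3-oxocyclopent-1-ene-1-carboxylate | COC(=O)C1=C(C)C(=O)CC1 | intermediate
4 | methyl (R)-3-hydroxy-2-methylcyclopent-1-ene-1-carboxylate | COC(=O)C1=C(C)[C@H](O)CC1 | intermediate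
5 | mixed orthoester, methyl (R)-3-(1,1-dimethoxyethoxy)-2-methylcyclopent-1-ene-1-carboxylate | COC(=O)C1=C(C)[C@H](OC(C)(OC)OC)CC1 | intermediate
6 | ketene acetal, methyl (R)-3-[(1-methoxyethenyl)oxy]-2-methylcyclopent-1-ene-1-carboxylate | COC(=O)C1=C(C)[C@H](OC(=C)OC)CC1 | intermediate
7 | methyl (S)-1-(2-methoxy-2-oxoethyl)-2-methylcyclopent-2-ene-1-carboxylate | CC1=CCC[C@]1(C(=O)OC)CC(=O)OC | intermediate
8 | methyl (S)-1-(2-methoxy-2-oxoethyl)-2-methyl-4-oxocyclopent-2-ene-1-carboxylate | CC1=CC(=O)C[C@]1(C(=O)OC)CC(=O)OC | intermediate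
9 | lithium cross-conjugated dienolate of 8 (O-lithio at C9) | CC1=CC([O-])=C[C@]1(C(=O)OC)CC(=O)OC.[Li+] | intermediate
10 | methyl 1-(2-methoxy-2-oxoethyl)-2-methyl-4-oxo-5-[2-(phenylsulfinyl)ethyl]cyclopent-2-ene-1-carboxylate, quaternary carbon as in 8, C8 and sulfur epimers | CC1=CC(=O)C(CCS(=O)c2ccccc2)[C@]1(C(=O)OC)CC(=O)OC | intermediate
11 | lithium enolate of 10 | CC1=CC([O-])=C(CCS(=O)c2ccccc2)[C@]1(C(=O)OC)CC(=O)OC.[Li+] | intermediate
12 | methyl 1-(2-methoxy-2-oxoethyl)-2,5-dimethyl-4-oxo-5-[2-(phenylsulfinyl)ethyl]cyclopent-2-ene-1-carboxylate, 5-methyl cis to ring CO2Me, sulfinylethyl cis to CH2CO2Me, sulfur epimers | CC1=CC(=O)[C@](C)(CCS(=O)c2ccccc2)[C@]1(C(=O)OC)CC(=O)OC | intermediate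
13 | benzoic acid | OC(=O)c1ccccc1 | starting material
14 | dilithium (cyclohexa-2,5-dien-1-ylidene)methanediolate (dianion from benzoic acid) | [O-]C([O-])=C1C=CCC=C1.[Li+].[Li+] | intermediate
15 | dilithium aldolate (C9 alkoxide, C19 carboxylate, both esters intact) | [O-][C@@]1(C2(C(=O)[O-])C=CCC=C2)C=C(C)[C@](CC(=O)OC)(C(=O)OC)[C@@]1(C)CCS(=O)c1ccccc1.[Li+].[Li+] | intermediate
16 | 1-[5-(methoxycarbonyl)-6,8-dimethyl-3-oxo-8-[2-(phenylsulfinyl)ethyl]-2-oxabicyclo[3.2.1]oct-6-en-1-yl]cyclohexa-2,5-diene-1-carboxylic acid, 8-methyl syn to the alkene bridge, sulfinylethyl syn to the lactone bridge | C1C(=O)O[C@@]2(C3(C(=O)O)C=CCC=C3)C=C(C)[C@]1(C(=O)OC)[C@@]2(C)CCS(=O)c1ccccc1 | intermediate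
17 | trifluoroacetoxysulfonium carboxylate zwitterion from 16 | C1C(=O)O[C@@]2(C3(C(=O)[O-])C=CCC=C3)C=C(C)[C@]1(C(=O)OC)[C@@]2(C)CC[S+](OC(=O)C(F)(F)F)c1ccccc1 | intermediate
18 | thionium carboxylate zwitterion (C6=S+Ph) | C1C(=O)O[C@@]2(C3(C(=O)[O-])C=CCC=C3)C=C(C)[C@]1(C(=O)OC)[C@@]2(C)CC=[S+]c1ccccc1 | intermediate
19 | seven-membered phenylthio lactone: C19(=O)–O–C6H(SPh)–C7H2–C8, spiro at C10 to the cyclohexa-2,5-diene and fused at C8–C9 to the oxabicyclooctenone, C6 epimers | C1C(=O)O[C@@]2(C3(C=CCC=C3)C(=O)OC(Sc3ccccc3)C4)C=C(C)[C@]1(C(=O)OC)[C@]24C | intermediate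
20 | α-acyloxyalkyl radical at C6 | C1C(=O)O[C@@]2(C3(C=CCC=C3)C(=O)O[CH]C4)C=C(C)[C@]1(C(=O)OC)[C@]24C | intermediate
21 | cyclised secondary radical at C4 | C1C(=O)O[C@@]23C=C(C)[C@]1(C(=O)OC)[C@@]2(C)C[C@@H]1OC(=O)[C@]32C=CC[CH][C@@H]12 | intermediate
22 | pentacyclic bis-lactone: target skeleton with C1=C2, C3 and C4 as CH2, ring D without methylene; C5–H anti to the γ-lactone bridge | C1C(=O)O[C@@]23C=C(C)[C@]1(C(=O)OC)[C@@]2(C)C[C@@H]1OC(=O)[C@]32C=CCC[C@@H]12 | intermediate
23 | ring-A enone (C1=C2–C3=O, C4 H2) | C1C(=O)O[C@@]23C=C(C)[C@]1(C(=O)OC)[C@@]2(C)C[C@@H]1OC(=O)[C@]32C=CC(=O)C[C@@H]12 | intermediate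
24 | 4-monomethyl enone (C4 epimers) | C1C(=O)O[C@@]23C=C(C)[C@]1(C(=O)OC)[C@@]2(C)C[C@@H]1OC(=O)[C@]32C=CC(=O)C(C)[C@@H]12 | intermediate
25 | 4,4-dimethyl enone | C1C(=O)O[C@@]23C=C(C)[C@]1(C(=O)OC)[C@@]2(C)C[C@@H]1OC(=O)[C@]32C=CC(=O)C(C)(C)[C@@H]12 | intermediate
26 | 4,4-dimethyl-3-ketone, ring A saturated | C1C(=O)O[C@@]23C=C(C)[C@]1(C(=O)OC)[C@@]2(C)C[C@@H]1OC(=O)[C@]32CCC(=O)C(C)(C)[C@@H]12 | intermediate
27 | axial (3S) alcohol, OH cis to C5–H | C1C(=O)O[C@@]23C=C(C)[C@]1(C(=O)OC)[C@@]2(C)C[C@@H]1OC(=O)[C@]32CC[C@H](O)C(C)(C)[C@@H]12 | intermediate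
28 | dilithium C3 alkoxide / δ-lactone enolate | C1=C([O-])O[C@@]23C=C(C)[C@]1(C(=O)OC)[C@@]2(C)C[C@@H]1OC(=O)[C@]32CC[C@H]([O-])C(C)(C)[C@@H]12.[Li+].[Li+] | intermediate
29 | Mannich base, α-(dimethylaminomethyl) δ-lactone (α-carbon epimers) | CN(C)CC1C(=O)O[C@@]23C=C(C)[C@]1(C(=O)OC)[C@@]2(C)C[C@@H]1OC(=O)[C@]32CC[C@H](O)C(C)(C)[C@@H]12 | intermediate
30 | trimethylammonium iodide of 29 | C[N+](C)(C)CC1C(=O)O[C@@]23C=C(C)[C@]1(C(=O)OC)[C@@]2(C)C[C@@H]1OC(=O)[C@]32CC[C@H](O)C(C)(C)[C@@H]12.[I-] | intermediate
31 | α-methylene δ-lactone alcohol | C=C1C(=O)O[C@@]23C=C(C)[C@]1(C(=O)OC)[C@@]2(C)C[C@@H]1OC(=O)[C@]32CC[C@H](O)C(C)(C)[C@@H]12 | intermediate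
32 | target | C=C1C(=O)O[C@@]23C=C(C)[C@]1(C(=O)OC)[C@@]2(C)C[C@@H]1OC(=O)[C@]32CC[C@H](OC(C)=O)C(C)(C)[C@@H]12 | target

Total step count: 16.
Longest linear sequence: 16 steps (1 to 32); benzoic acid 13 enters at step 8.

Steps most likely to fail

Step 10 (key step). What may go wrong: hydrogen transfer to the C6 radical before it cyclises; poor discrimination between the two diene arms, since the chair closure of ring B has to accept the C8 methyl syn to the forming lactone bridge; and abstraction of a bis-allylic ring-A hydrogen followed by aromatising β-scission. The fallback sets out from 19 and comes back at 23. Oxidation of 19 with excess t-BuOOH and Rh2(C6H10NO)4 at the bis-allylic CH2 and at sulfur should give the cyclohexa-2,5-dienone sulfoxide F6. Thermolysis (toluene, 110 °C) should give the dienone enol lactone F7 by syn-elimination of benzenesulfenic acid. Hydrogen-atom-transfer-initiated reductive olefin coupling (Fe(C5H7O2)3, PhSiH3, EtOH, 60 °C) then delivers hydrogen to C7. The same α-acyloxy radical adds to the electron-poor dienone arm, which can no longer aromatise by hydrogen loss, and enone 23 results directly, so step 11 is not needed.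

Step 8. What may go wrong: proton transfer from the γ-methyl or ester α-positions of 12 to the strongly basic dianion, and retro-aldol cleavage outrunning lactonisation. The fallback sets out from 13 (with 12) and comes back at 16; it separates the reduction from the carbon–carbon bond formation. Benzoic acid is reduced on its own (Li, NH3; NH4Cl) to cyclohexa-2,5-diene-1-carboxylic acid F1. Esterification with 2-(trimethylsilyl)ethanol (dicyclohexylcarbodiimide, 4-(dimethylamino)pyridine) gives 2-(trimethylsilyl)ethyl cyclohexa-2,5-diene-1-carboxylate F2. Its lithium enolate (LiN(i-Pr)2) is transmetalated with CeCl3 and added to 12; the less basic cerium ester enolate should favour addition, and lactonisation gives the coupled silylethyl ester F3. Bu4NF in THF then releases acid 16.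

Step 9. What may go wrong: intermolecular capture of the thionium ion or its elimination to a vinyl sulfide outcompeting the seven-membered ring closure, and ionisation of the allylic tertiary δ-lactone by the trifluoroacetic acid formed. The fallback sets out from 16 and comes back at 22; it uses a different radical precursor. The Pummerer reaction is run without internal capture ((CF3CO)2O, then aq. NaHCO3) to unmask the aldehyde acid F4. The acid is converted into its chloride with 1-chloro-N,N,2-trimethylprop-1-en-1-amine and allowed to add across the aldehyde (ZnCl2 cat.) to the cyclic 1-chloroalkyl ester F5. Chlorine abstraction with (Me3Si)3SiH and azobisisobutyronitrile (benzene, 80 °C) generates the same C6 radical, which should close to 22.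

Further compounds
F1 | step 8 | cyclohexa-2,5-diene-1-carboxylic acid | OC(=O)C1C=CCC=C1
F2 | step 8 | 2-(trimethylsilyl)ethyl cyclohexa-2,5-diene-1-carboxylate | C[Si](C)(C)CCOC(=O)C1C=CCC=C1
F3 | step 8 | 2-(trimethylsilyl)ethyl ester of acid 16 | C1C(=O)O[C@@]2(C3(C(=O)OCC[Si](C)(C)C)C=CCC=C3)C=C(C)[C@]1(C(=O)OC)[C@@]2(C)CCS(=O)c1ccccc1
F4 | step 9 | aldehyde acid (C6 formyl, C19 carboxylic acid) | C1C(=O)O[C@@]2(C3(C(=O)O)C=CCC=C3)C=C(C)[C@]1(C(=O)OC)[C@@]2(C)CC=O
F5 | step 9 | seven-membered 1-chloroalkyl lactone (chlorine on C6, C6 epimers) | C1C(=O)O[C@@]2(C3(C=CCC=C3)C(=O)OC(Cl)C4)C=C(C)[C@]1(C(=O)OC)[C@]24C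
F6 | step 10 | cyclohexa-2,5-dienone α-acyloxy sulfoxide | C1C(=O)O[C@@]2(C3(C=CC(=O)C=C3)C(=O)OC(S(=O)c3ccccc3)C4)C=C(C)[C@]1(C(=O)OC)[C@]24C
F7 | step 10 | cyclohexa-2,5-dienone enol lactone (C6=C7) | C1C(=O)O[C@@]2(C3(C=CC(=O)C=C3)C(=O)OC=C4)C=C(C)[C@]1(C(=O)OC)[C@]24C
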